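Blue is the flask you are asked about, followed so far to 10.0 h: a closed, stirred flask of substrate and protic impurity under a held gas phase.

| setting | blue | flask |
|---|---|---|
| substrate | 0.13 M | 0.13 M |
| gas phase | 5.6 mM (held) | 5.6 mM (held) |
| protic impurity | 0.026 M | 0.0260 M |
| remark | the very flask that is asked about, followed so far |  |
| time |  | 5.0 d |

- blue (time / h: target / %): 0.833: 2; 1.33: 6; 2.00: 8; 2.50: 10; 4.00: 16; 6.00: 25; 10.0: 37

(each reading ± 2 percentage points)

- at the start none of the gas phase is in solution

- target at 5.0 d, in percent of the substrate charged
- concentration of dissolved gas in solution at 12 h, in percent of saturation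
- the change that raises the amount of target at 5.0 d, in percent of the substrate charged most ("none" if none brings more than 2 percentage points) (north / east / none)
- amount of target at 5.0 d, in percent of the substrate charged, after east

- north: doubling the saturation concentration of gas phase, all else as stated
- east: doubling the transfer coefficient of the gas phase, all else as stated

Replace the blue curve by its mean. Target at the last reading, spread over the time, gives a mean rate of 4.81 mM h⁻¹. The charge 0.13 M divided by that rate gives 1.13 d, the clearing time: what the charge needs at the mean rate. It is shorter than the 5.0 d asked about, by a factor of 4.42.

The weak link is the mean itself. In blue, the rate read over the first 4.00 h is 5.20 mM h⁻¹ and over the rest 4.55 mM h⁻¹, slower, though readings scatter by 2 percentage points. So reforge it: let the rate fall in proportion to the substrate left, a pseudo-first-order decay. With target counted as substrate lost, the last blue reading then gives a constant of 0.0462 h⁻¹, and this estimate leaves 0.391% of the substrate at 5.0 d. That small rest is the estimate you can commit to, but the blue readings follow target alone and give no yield from this reckoning.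

The forecast gives 80% target, and 80% target after east, saying “The limit is therefore stoichiometric”. For dissolved gas at 12 h it gives 65% of saturation. Its best change is none. The yield figure is its own, not mine.

The flask gives 80.2% target, and 83.2% target after east. Its dissolved gas at 12 h stands at 65.4% of saturation. The best change is north, worth 8.5 points against 2.9 points for east.

    dissolved gas + protic impurity → quenched reagent (k = 3.70 M⁻¹ h⁻¹)
    substrate → side product (k = 0.0140 h⁻¹)
    substrate + dissolved gas → target (k = 16.0 M⁻¹ h⁻¹)
    2 dissolved gas → homo dimer (k = 5.70 M⁻¹ h⁻¹)
    gas phase ⇌ dissolved gas, rate k5*(csat - [dissolved gas]) (kL = 2.10 h⁻¹)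

This flask held 0.579% of its substrate at 2.50 d, past the clearing time of 1.13 d, and ended with 19.8% as side product. The neighbour charged with 0.52 M of substrate has, at blue's mean rate, a clearing time of 4.50 d, shorter than 5.0 d. It ended with 0.0090% of its substrate left, 31.3% as side product and 68.7% as target.

All runs are simulated with constants of no real substance; scatter was added.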